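The route rests on cutting the O3–C7 bond of ring B. C7 is benzylic to ring C and para to O4 of ring C, so a free O4–H phenol can be oxidised to a p-quinone methide whose exocyclic carbon is C7; the 3-hydroxyl of ring A (the enal arene) then adds to C7. One operation thus closes ring B, forms O3–C7 and sets C7 trans to C8, a centre bought with (R)-trityl glycidyl ether. The precursor is a deoxy triol: a 3-hydroxy-4-alkoxybenzaldehyde whose ether carbon C8 carries free CH2OH (C9) and a 3-bromo-4-hydroxybenzyl group. The bromine later serves to build cis ring D on ring C.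

Key step: step 6

Labels: ring A is the arene that ends up carrying the enal, ring B the dioxane fused to it, ring C the central arene, ring D the dioxane fused to ring C, ring E the catechol. In ring B the aryl-bearing carbon is C7, its neighbour C8 and the hydroxymethyl carbon C9 (C7', C8', C9' in ring D). O3 and O4 of an arene lie meta and para to its carbon substituent.

Assumption: the C9 hydroxyl is left unprotected from the key step onward, because a primary hydroxyl can reach neither the quinone methide carbon (it would form an oxetane) nor the aryl bromide (meta bridge), and this removes any late Lewis-acid debenzylation next to the enal and the benzylic aryl ethers.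

Step 1
Reactants: 1 2-bromo-4-iodophenol
Product: 2 2-bromo-4-iodo-1-(methoxymethoxy)benzene
Conditions: MOMCl, i-Pr2NEt, CH2Cl2, 0 °C → rt
Reagents that add atoms: chloromethyl methyl ether, COCCl
Why: Phenol O-alkylation with an α-chloro ether (MOM protection, Williamson type) masks the acidic hydroxyl for the organomagnesium step and installs an acetal that later falls in aqueous acid.

Step 2
Reactants: 2 2-bromo-4-iodo-1-(methoxymethoxy)benzene; 3 (2R)-2-[(triphenylmethoxy)methyl]oxirane ((R)-trityl glycidyl ether)
Product: 5 (2R)-1-[3-bromo-4-(methoxymethoxy)phenyl]-3-(triphenylmethoxy)propan-2-ol, via arylmagnesium chloride 4 (not isolated)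
Conditions: i-PrMgCl·LiCl, THF, −20 °C; then CuI (10 mol%), 3, −20 → 0 °C; aq. NH4Cl
Reagents that add atoms: none
Why: Iodine–magnesium exchange is much faster at C–I than at C–Br, and the copper-catalysed SN2 opening of the terminal epoxide by the aryl Grignard reagent occurs at the unsubstituted CH2, so the bought stereocentre (the later C8) is not touched and stays R.

Step 3
Reactants: 6 4-fluoro-3-hydroxybenzaldehyde
Product: 7 4-fluoro-3-(methoxymethoxy)benzaldehyde
Conditions: MOMCl, i-Pr2NEt, CH2Cl2, 0 °C → rt
Reagents that add atoms: chloromethyl methyl ether, COCCl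
Why: MOM protection (phenol O-alkylation) prevents formation of a phenoxide that would shut the arene down toward nucleophilic aromatic substitution.

Step 4
Reactants: 5 (2R)-1-[3-bromo-4-(methoxymethoxy)phenyl]-3-(triphenylmethoxy)propan-2-ol; 7 4-fluoro-3-(methoxymethoxy)benzaldehyde
Product: 8 4-{[(2R)-1-[3-bromo-4-(methoxymethoxy)phenyl]-3-(triphenylmethoxy)propan-2-yl]oxy}-3-(methoxymethoxy)benzaldehyde
Conditions: KN(SiMe3)2, THF, 0 °C; then 7, DMF, 0 °C → rt
Reagents that add atoms: none
Why: Nucleophilic aromatic substitution (addition–elimination through a Meisenheimer complex) of the potassium alkoxide at the fluorine-bearing carbon para to the formyl group forms the C8–O4 aryl ether, and since only the O–H bond of the carbinol is broken the centre keeps its configuration (R).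

Step 5
Reactants: 8 4-{[(2R)-1-[3-bromo-4-(methoxymethoxy)phenyl]-3-(triphenylmethoxy)propan-2-yl]oxy}-3-(methoxymethoxy)benzaldehyde
Product: 9 4-{[(2R)-1-(3-bromo-4-hydroxyphenyl)-3-hydroxypropan-2-yl]oxy}-3-hydroxybenzaldehyde
Conditions: aq. HCl (3 M), THF, 45 °C
Reagents that add atoms: none
Why: Acid hydrolysis of the two aryl MOM acetals and SN1 solvolysis of the trityl ether free both phenols and the C9 hydroxyl in one operation, while the aryl alkyl ether, the aryl bromide and the aldehyde are inert to dilute aqueous acid.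

Step 6
Reactants: 9 4-{[(2R)-1-(3-bromo-4-hydroxyphenyl)-3-hydroxypropan-2-yl]oxy}-3-hydroxybenzaldehyde
Product: 11 (2S,3S)-3-(3-bromo-4-hydroxyphenyl)-2-(hydroxymethyl)-2,3-dihydro-1,4-benzodioxine-6-carbaldehyde, via p-quinone methide 10 (not isolated)
Conditions: DDQ (1.05 equiv), 1,4-dioxane, 20 °C
Reagents that add atoms: none
Why: DDQ takes hydride from the benzylic C7–H of the 4-alkyl-2-bromophenol with loss of the phenolic proton (a two-electron dehydrogenation) to give p-quinone methide 10, and the ring A 3-hydroxyl then adds to the exocyclic carbon C7 in conjugate fashion, which restores the aromaticity of ring C. The closest known reaction types are the DDQ dehydrogenative cyclisation of 2-hydroxy-1,3-diarylpropanes to flavans and the internal phenol capture of 8-O-4 quinone methides that gives trans-benzodioxanes in the oxidative coupling of catechol phenylpropanoids. Ring B closes by a 6-exo-trig oxa-Michael addition. The new centre C7 is controlled by the chiral-pool centre C8: a chair-like transition state places the aryl group and CH2OH both equatorial, and because the p-hydroxybenzyl aryl ether can reopen to 10, any cis isomer should drain into the trans (7S,8S) product. The step needs chemoselectivity between the two phenols, secured because only the ring C phenol has a para benzylic C–H and the ring A phenol is deactivated by the formyl group. The free C9 hydroxyl cannot compete since it would have to form an oxetane, and DDQ is held near one equivalent so that the product, which still carries a C7–H, is not oxidised again.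

Step 7
Reactants: 12 ethyl (2E)-3-(3,4-dihydroxyphenyl)prop-2-enoate (ethyl caffeate)
Product: 13 ethyl (2E)-3-[3,4-bis(methoxymethoxy)phenyl]prop-2-enoate
Conditions: MOMCl, i-Pr2NEt, CH2Cl2, 0 °C → rt
Reagents that add atoms: chloromethyl methyl ether, COCCl
Why: Double phenol O-alkylation (MOM protection) gives base-stable acetals that should survive hydride, hot carbonate and the ylide and that fall in the final aqueous acid step.

Step 8
Reactants: 13 ethyl (2E)-3-[3,4-bis(methoxymethoxy)phenyl]prop-2-enoate
Product: 14 (2E)-3-[3,4-bis(methoxymethoxy)phenyl]prop-2-en-1-ol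
Conditions: i-Bu2AlH, CH2Cl2, −78 °C; aq. potassium sodium tartrate
Reagents that add atoms: none
Why: 1,2-Reduction of the conjugated ester by the aluminium hydride gives the (E)-allylic alcohol without touching the alkene or the acetals.

Step 9
Reactants: 14 (2E)-3-[3,4-bis(methoxymethoxy)phenyl]prop-2-en-1-ol
Product: 15 [(2S,3S)-3-[3,4-bis(methoxymethoxy)phenyl]oxiran-2-yl]methanol
Conditions: Ti(Oi-Pr)4 (10 mol%), L-(+)-diisopropyl tartrate (12 mol%), t-BuOOH, 4 Å molecular sieves, CH2Cl2, −20 °C; NaOH/brine work-up
Reagents that add atoms: tert-butyl hydroperoxide, CC(C)(C)OO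
Why: Sharpless asymmetric epoxidation, in which the titanium L-(+)-tartrate complex delivers the peroxide oxygen to one face of the (E)-allylic alcohol and so sets both C7' and C8' as (2S,3S), is run in its catalytic molecular-sieve form with a basic work-up because the electron-rich benzylic epoxide is acid-labile.

Step 10
Reactants: 15 [(2S,3S)-3-[3,4-bis(methoxymethoxy)phenyl]oxiran-2-yl]methanol
Product: 16 (2S,3S)-2-[3,4-bis(methoxymethoxy)phenyl]-3-[(triphenylmethoxy)methyl]oxirane
Conditions: TrCl, Et3N, DMAP (cat.), CH2Cl2, 0 °C → rt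
Reagents that add atoms: trityl chloride, ClC(c1ccccc1)(c1ccccc1)c1ccccc1
Why: Tritylation of the primary hydroxyl (SN1 through the trityl cation under amine base) gives an ether that cannot migrate to a neighbouring alkoxide as a silyl group could and that is removed together with the MOM groups at the end.

Step 11
Reactants: 11 (2S,3S)-3-(3-bromo-4-hydroxyphenyl)-2-(hydroxymethyl)-2,3-dihydro-1,4-benzodioxine-6-carbaldehyde; 16 (2S,3S)-2-[3,4-bis(methoxymethoxy)phenyl]-3-[(triphenylmethoxy)methyl]oxirane
Product: 18 (2S,3S)-3-{(2R,3S)-2-[3,4-bis(methoxymethoxy)phenyl]-3-[(triphenylmethoxy)methyl]-2,3-dihydro-1,4-benzodioxin-6-yl}-2-(hydroxymethyl)-2,3-dihydro-1,4-benzodioxine-6-carbaldehyde, via ring-opened alcohol 17 (not isolated)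
Conditions: Cs2CO3, DMF, 65 °C; then CuI (10 mol%), 1,10-phenanthroline (20 mol%), 110 °C
Reagents that add atoms: none
Why: Phenoxide SN2 opening of the epoxide at its benzylic carbon with inversion (C7' becomes R) is followed by Ullmann-type copper-catalysed intramolecular C–O coupling of the C8' alkoxide with the aryl bromide with retention (C8' stays S), so the trans epoxide is translated into cis ring D with O4 of ring C on C7' and O3 on C8'.

Step 12
Reactants: 18 (2S,3S)-3-{(2R,3S)-2-[3,4-bis(methoxymethoxy)phenyl]-3-[(triphenylmethoxy)methyl]-2,3-dihydro-1,4-benzodioxin-6-yl}-2-(hydroxymethyl)-2,3-dihydro-1,4-benzodioxine-6-carbaldehyde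
Product: 19 (2E)-3-[(2S,3S)-3-{(2R,3S)-2-[3,4-bis(methoxymethoxy)phenyl]-3-[(triphenylmethoxy)methyl]-2,3-dihydro-1,4-benzodioxin-6-yl}-2-(hydroxymethyl)-2,3-dihydro-1,4-benzodioxin-6-yl]prop-2-enal
Conditions: Ph3P=CHCHO (1.2 equiv), toluene, 80 °C
Reagents that add atoms: (triphenylphosphoranylidene)acetaldehyde, O=CC=P(c1ccccc1)(c1ccccc1)c1ccccc1
Why: Wittig olefination with the formyl-stabilised ylide converts the aryl aldehyde into the (E)-enal under neutral conditions that leave the free C9 hydroxyl, the acetals and the trityl ether alone.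

Step 13
Reactants: 19 (2E)-3-[(2S,3S)-3-{(2R,3S)-2-[3,4-bis(methoxymethoxy)phenyl]-3-[(triphenylmethoxy)methyl]-2,3-dihydro-1,4-benzodioxin-6-yl}-2-(hydroxymethyl)-2,3-dihydro-1,4-benzodioxin-6-yl]prop-2-enal
Product: 20 (2E)-3-{(2S,3S)-3-[(2R,3S)-2-(3,4-dihydroxyphenyl)-3-(hydroxymethyl)-2,3-dihydro-1,4-benzodioxin-6-yl]-2-(hydroxymethyl)-2,3-dihydro-1,4-benzodioxin-6-yl}prop-2-enal (CNP0302404.1)
Conditions: aq. HCl (3 M), THF, 25 °C
Reagents that add atoms: none
Why: Acid hydrolysis of the two aryl MOM acetals and SN1 cleavage of the trityl ether free the catechol and the C9' hydroxyl, under conditions kept as mild and short as possible for the enal and for the benzylic aryl ethers of rings B and D.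

Compound list
1 | 2-bromo-4-iodophenol | Oc1ccc(I)cc1Br | starting material
2 | 2-bromo-4-iodo-1-(methoxymethoxy)benzene | COCOc1ccc(I)cc1Br | intermediate
3 | (2R)-2-[(triphenylmethoxy)methyl]oxirane ((R)-trityl glycidyl ether) | C(OC[C@H]1CO1)(c1ccccc1)(c1ccccc1)c1ccccc1 | starting material
4 | [3-bromo-4-(methoxymethoxy)phenyl]magnesium chloride | COCOc1ccc([Mg]Cl)cc1Br | intermediate
5 | (2R)-1-[3-bromo-4-(methoxymethoxy)phenyl]-3-(triphenylmethoxy)propan-2-ol | O[C@@H](COC(c1ccccc1)(c1ccccc1)c1ccccc1)Cc1ccc(OCOC)c(Br)c1 | intermediate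
6 | 4-fluoro-3-hydroxybenzaldehyde | O=Cc1ccc(F)c(O)c1 | starting material
7 | 4-fluoro-3-(methoxymethoxy)benzaldehyde | O=Cc1ccc(F)c(OCOC)c1 | intermediate
8 | 4-{[(2R)-1-[3-bromo-4-(methoxymethoxy)phenyl]-3-(triphenylmethoxy)propan-2-yl]oxy}-3-(methoxymethoxy)benzaldehyde | O=Cc1ccc(O[C@@H](COC(c2ccccc2)(c2ccccc2)c2ccccc2)Cc2ccc(OCOC)c(Br)c2)c(OCOC)c1 | intermediate
9 | 4-{[(2R)-1-(3-bromo-4-hydroxyphenyl)-3-hydroxypropan-2-yl]oxy}-3-hydroxybenzaldehyde | O=Cc1ccc(O[C@@H](CO)Cc2ccc(O)c(Br)c2)c(O)c1 | intermediate
10 | 4-{[(2R)-1-(3-bromo-4-oxocyclohexa-2,5-dien-1-ylidene)-3-hydroxypropan-2-yl]oxy}-3-hydroxybenzaldehyde (p-quinone methide) | O=Cc1ccc(O[C@@H](CO)C=C2C=CC(=O)C(Br)=C2)c(O)c1 | intermediate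
11 | (2S,3S)-3-(3-bromo-4-hydroxyphenyl)-2-(hydroxymethyl)-2,3-dihydro-1,4-benzodioxine-6-carbaldehyde | O=Cc1ccc2c(c1)O[C@@H](c1ccc(O)c(Br)c1)[C@H](CO)O2 | intermediate
12 | ethyl (2E)-3-(3,4-dihydroxyphenyl)prop-2-enoate (ethyl caffeate) | CCOC(=O)/C=C/c1ccc(O)c(O)c1 | starting material
13 | ethyl (2E)-3-[3,4-bis(methoxymethoxy)phenyl]prop-2-enoate | CCOC(=O)/C=C/c1ccc(OCOC)c(OCOC)c1 | intermediate
14 | (2E)-3-[3,4-bis(methoxymethoxy)phenyl]prop-2-en-1-ol | OC/C=C/c1ccc(OCOC)c(OCOC)c1 | intermediate
15 | [(2S,3S)-3-[3,4-bis(methoxymethoxy)phenyl]oxiran-2-yl]methanol | OC[C@@H]1O[C@H]1c1ccc(OCOC)c(OCOC)c1 | intermediate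
16 | (2S,3S)-2-[3,4-bis(methoxymethoxy)phenyl]-3-[(triphenylmethoxy)methyl]oxirane | C(OC[C@@H]1O[C@H]1c1ccc(OCOC)c(OCOC)c1)(c1ccccc1)(c1ccccc1)c1ccccc1 | intermediate
17 | (2S,3S)-3-[3-bromo-4-({(1R,2S)-1-[3,4-bis(methoxymethoxy)phenyl]-2-hydroxy-3-(triphenylmethoxy)propyl}oxy)phenyl]-2-(hydroxymethyl)-2,3-dihydro-1,4-benzodioxine-6-carbaldehyde | O=Cc1ccc2c(c1)O[C@@H](c1ccc(O[C@@H]([C@@H](O)COC(c3ccccc3)(c3ccccc3)c3ccccc3)c3ccc(OCOC)c(OCOC)c3)c(Br)c1)[C@H](CO)O2 | intermediate
18 | (2S,3S)-3-{(2R,3S)-2-[3,4-bis(methoxymethoxy)phenyl]-3-[(triphenylmethoxy)methyl]-2,3-dihydro-1,4-benzodioxin-6-yl}-2-(hydroxymethyl)-2,3-dihydro-1,4-benzodioxine-6-carbaldehyde | O=Cc1ccc2c(c1)O[C@@H](c1ccc3c(c1)O[C@@H](COC(c4ccccc4)(c4ccccc4)c4ccccc4)[C@@H](c1ccc(OCOC)c(OCOC)c1)O3)[C@H](CO)O2 | intermediate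
19 | (2E)-3-[(2S,3S)-3-{(2R,3S)-2-[3,4-bis(methoxymethoxy)phenyl]-3-[(triphenylmethoxy)methyl]-2,3-dihydro-1,4-benzodioxin-6-yl}-2-(hydroxymethyl)-2,3-dihydro-1,4-benzodioxin-6-yl]prop-2-enal | O=C/C=C/c1ccc2c(c1)O[C@@H](c1ccc3c(c1)O[C@@H](COC(c4ccccc4)(c4ccccc4)c4ccccc4)[C@@H](c1ccc(OCOC)c(OCOC)c1)O3)[C@H](CO)O2 | intermediate
20 | (2E)-3-{(2S,3S)-3-[(2R,3S)-2-(3,4-dihydroxyphenyl)-3-(hydroxymethyl)-2,3-dihydro-1,4-benzodioxin-6-yl]-2-(hydroxymethyl)-2,3-dihydro-1,4-benzodioxin-6-yl}prop-2-enal (CNP0302404.1) | O=C/C=C/c1ccc2c(c1)O[C@@H](c1ccc3c(c1)O[C@@H](CO)[C@@H](c1ccc(O)c(O)c1)O3)[C@H](CO)O2 | target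

Total step count: 13.
Longest linear sequence: 8 steps (steps 1, 2, 4, 5, 6, 11, 12, 13). Step 3 and steps 7–10 are side branches.

Steps most likely to fail

1. Step 6 (key step). Hydride abstraction at C7 is slowed by the bromine and by the β-aryloxy group, while the product keeps an oxygen-flanked C7–H. A second oxidation of the product, or tautomerisation and oligomerisation of the quinone methide, may therefore outrun closure by the weakly nucleophilic ring A hydroxyl. Fallback, from 9 back to 11, separates oxidation from ring closure. Compound 9 is treated with DDQ (1.05 equiv) in methanol at 0 °C, so that the solvent in large excess intercepts the quinone methide as soon as it forms. This should give the benzylic methyl ether 4-{[(2S)-1-(3-bromo-4-hydroxyphenyl)-3-hydroxy-1-methoxypropan-2-yl]oxy}-3-hydroxybenzaldehyde F1 as a mixture of C7 epimers (the C8 descriptor reads S only because C7 now outranks C9). After removal of the reduced quinone, catalytic TsOH·H2O in MeCN at rt ionises the p-hydroxybenzyl methyl ether, and the ring A hydroxyl closes ring B under thermodynamic control (acid-mediated SN1-type benzodioxane cyclisation). This should give trans 11 with no oxidant present.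

2. Step 11. Opening by the ortho-brominated phenoxide may be slow, and the electron-rich benzylic epoxide may ionise, which would erode the inversion at C7'. The copper-mediated closure at the hindered secondary alkoxide may also stall while the aldehyde sits in carbonate at 110 °C. Fallback, from 11 and 16 back to 18, replaces the one-pot copper tandem by two separate operations with a different bond-forming manifold for the second. The opening is run alone (Cs2CO3, DMF, 60 °C) and the ring-opened alcohol 17 is isolated and checked for diastereomeric purity. Ring D is then closed by palladium-catalysed intramolecular alkoxide arylation (Pd(OAc)2, 2-(di-tert-butylphosphino)-1,1'-binaphthyl, Cs2CO3, toluene, 70 °C). This proceeds by oxidative addition of the aryl bromide to zerovalent palladium, alkoxide exchange and C–O reductive elimination with retention at C8', and should give 18. No compound outside the compound list arises on this detour (F0).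

3. Step 9. The titanium Lewis acid may open the electron-rich benzylic epoxide during the reaction or the work-up, with loss of material and of enantiomeric purity. Fallback, from 14 back to 16, reverses the order of protection and epoxidation and avoids titanium. Alcohol 14 is tritylated (TrCl, Et3N, DMAP, CH2Cl2) to 1,2-bis(methoxymethoxy)-4-[(1E)-3-(triphenylmethoxy)prop-1-en-1-yl]benzene F2. This is epoxidised by the Shi protocol with the L-fructose-derived enantiomer of the usual ketone catalyst (KHSO5 as 2KHSO5·KHSO4·K2SO4, K2CO3, Bu4NHSO4, MeCN–dimethoxymethane–aqueous buffer of pH about 10.5, 0 °C). The chiral dioxirane attacks the (E)-alkene through the spiro transition state. Since the D-fructose ketone gives the (R,R) series with (E)-β-substituted styrenes, its enantiomer should give 16 directly, in a basic medium that spares the epoxide.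

Further compounds
F1 | step 6 | 4-{[(2S)-1-(3-bromo-4-hydroxyphenyl)-3-hydroxy-1-methoxypropan-2-yl]oxy}-3-hydroxybenzaldehyde (both C1 epimers) | O=Cc1ccc(O[C@@H](CO)C(OC)c2ccc(O)c(Br)c2)c(O)c1
F0 | step 11 | none | none
F2 | step 9 | 1,2-bis(methoxymethoxy)-4-[(1E)-3-(triphenylmethoxy)prop-1-en-1-yl]benzene | C(OC/C=C/c1ccc(OCOC)c(OCOC)c1)(c1ccccc1)(c1ccccc1)c1ccccc1
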